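**Plan**
1. Cuts: C11=C12 and C11'=C12' (two Wittig reactions on the C10 trienedial). Then C8–C9 (left) and C6'–C7' (right), both Sonogashira. Then, in the dihydroxy ring, C1–C2 (Ireland–Claisen ring contraction) and C5–C6 (alkenyl-metal addition).
2. Enabling feature: in the 3,4-dihydroxy ring the tetrasubstituted C5=C6 bond lies γ,δ to a carbonyl placed on C2, through the quaternary C1. A helper carboxyl on C2 therefore exposes a Claisen retron. The retro-[3,3] shift breaks C1–C2, moves the alkene to C6=C1 (an isopropylidene) and ties the carboxyl oxygen to C5, which gives a δ-lactone.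
3. That lactone, C(=O)–C2H2–C3H(O)–C4H(O)–C5(O)–CH3, is a 5-C-alkenyl 2,6-dideoxyhexono-1,5-lactone. Its six carbons and its cis-3,4-diol are those of D-digitoxose.
4. Forward: digitoxose → 5-keto ester → addition of Me2C=C(M)–C≡C–TIPS with lactonisation → ring contraction closes the carbocycle → Barton decarboxylation removes the helper carbon → C15 phosphonium salt. The second ring comes ready-made in actinol. C15 + C10 + C15 are joined last.
5. Stereochemistry: C3/C4 are C3/C4 of D-digitoxose and C3' comes from (4R,6R)-actinol. Lactone C5 and acid C2 are transient centres, so both epimers converge. The E-alkenes come from an E-iodide, an E-enynol, the all-E dial and Wittig olefination with thermal Z→E relaxation.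

Key step: step 6

Assumption: D-digitoxose, 1,1-dibromo-2-methylprop-1-ene, (4R,6R)-actinol, (E)-3-methylpent-2-en-4-yn-1-ol and the C10 trienedial are taken as catalogue chemicals. Ring atoms carry carotenoid numbers (C1 = CMe2, C2 = CH2, C3/C4 = carbinols, C5 = C–Me, C6 = C–alkynyl).

**Step 1**
Reactants: 1 D-digitoxose
Product: 2 2,6-dideoxy-3,4-O-isopropylidene-D-ribo-hexopyranose (anomeric mixture)
Conditions: 2-methoxypropene, PPTS (cat.), DMF, 0 °C
Reagents that add atoms: 2-methoxypropene, COC(C)=C
Why: Kinetic acid-catalysed acetonide formation picks the only cis-1,2-diol of the pyranose form (O3/O4), as it does with 2-deoxy-D-ribose, and touches no stereocentre.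

**Step 2**
Reactants: 2 acetonide lactol
Product: 4 methyl 2,6-dideoxy-3,4-O-isopropylidene-D-ribo-hexonate (5-OH free), via δ-lactone 3 (not isolated)
Conditions: I2, K2CO3, MeOH, rt
Reagents that add atoms: methanol, CO
Why: Hypoiodite oxidation of the lactol and base-catalysed methanolysis of the lactone in one pot (oxidative esterification) fix sugar C1 at the ester level and free O5–H, while secondary alcohols are inert under these conditions.

**Step 3**
Reactants: 4 hydroxy ester
Product: 5 methyl 2-[(4S,5S)-5-acetyl-2,2-dimethyl-1,3-dioxolan-4-yl]acetate (5-keto ester)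
Conditions: Dess–Martin periodinane, CH2Cl2, 0 °C → rt
Reagents that add atoms: none
Why: Dess–Martin oxidation works without base, so the redundant C5 carbinol should become the methyl ketone without epimerising the α-alkoxy centre C4 or eliminating O3.

**Step 4**
Reactants: 6 1,1-dibromo-2-methylprop-1-ene (excess); 7 (triisopropylsilyl)acetylene
Product: 8 (3-bromo-4-methylpent-3-en-1-yn-1-yl)triisopropylsilane
Conditions: PdCl2(PPh3)2 (cat.), CuI (cat.), Et3N, THF, rt
Reagents that add atoms: none
Why: Sonogashira mono-alkynylation of a gem-dibromoalkene raises no E/Z question because the two bromines are equivalent, and the excess of 6 holds back the second coupling.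

**Step 5**
Reactants: 8 bromoenyne; 5 keto ester
Product: 12 2,6-dideoxy-3,4-O-isopropylidene-5-C-[4-methyl-1-(triisopropylsilyl)pent-3-en-1-yn-3-yl]hexono-1,5-lactone (both C5 epimers), via alkenyllithium 9 (not isolated), via alkenylcerium dichloride 10 (not isolated), via open-chain tertiary alkoxide 11 (not isolated)
Conditions: t-BuLi (2 equiv), Et2O–THF, −78 °C; anhydrous CeCl3, THF, −78 °C; 5, −78 → 0 °C; aq. NH4Cl
Reagents that add atoms: none
Why: Br/Li exchange and transmetalation give a weakly basic organocerium reagent that adds 1,2 to the ketone faster than to the ester and without enolisation, and the tertiary alkoxide then lactonises on the methyl ester; polar Felkin–Anh attack anti to O4 should favour the epimer with the alkenyl group trans to O4, but C5 is erased later, so the mixture is used.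

**Step 6**
Reactants: 12 5-C-alkenyl δ-lactone (epimer mixture)
Product: 14 tert-butyldimethylsilyl (3S,4R)-3,4-(isopropylidenedioxy)-1,1,5-trimethyl-6-[(triisopropylsilyl)ethynyl]cyclohex-5-ene-2-carboxylate (C2 epimers), via silyl ketene acetal 13 (not isolated)
Conditions: TBSCl, DMPU, THF, −78 °C, then LDA (internal quench), −78 → 0 °C; change to toluene (trace Et3N), 100 °C
Reagents that add atoms: tert-butyldimethylsilyl chloride, CC(C)(C)[Si](C)(C)Cl
Why: LDA removes a C2 proton (the only acidic C–H of 12) in the presence of TBSCl, so the lactone enolate is O-silylated to the cyclic ketene acetal 13 before it can expel O3, and on heating the array C2=C(OTBS)–O–C5–C6=C1 undergoes a concerted suprafacial [3,3] shift in which C1–C2 forms while O–C5 breaks. The closest known reaction type is the Ireland–Claisen ring contraction of 6-alkenyl δ-lactones and 6-alkenyl-1,4-dioxan-2-ones to cyclohexene- and dihydropyran-carboxylic acids. The six-membered carbocycle closes by sigmatropic transposition of the six-membered lactone through the boat-like, bicyclo[2.2.2]octane-shaped transition state (bridges C3–C4, C(OTBS)–O and C6=C1) that the short tether enforces, which creates the quaternary C1 and makes the new C5=C6 bond endocyclic, with methyl, alkynyl and CMe2 already in place and no E/Z question. The one new stereocentre, C2, is set by chirality transfer from C5 (C1 is delivered to the face of the ketene acetal on which the alkenyl group stands) and is deleted in step 7, so both C5 epimers funnel into one compound, the epimer with the alkenyl group on the acetonide face merely needing longer heating, while C3 and C4 are spectators and keep the sugar configuration. The step needs O-silylation to outrun β-elimination, which the internal quench at −78 °C and the known persistence of β-oxygenated sugar-lactone enolates at that temperature should secure. It also needs rearrangement to outrun ionisation of the tertiary allylic C5–O bond, which the acid-free non-polar medium should secure, and even an ion-pair pathway can only recombine at C1, because attack at C5 would give a cyclobutane.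

**Step 7**
Reactants: 14 silyl ester
Product: 17 acetonide of (3S,4R)-1,1,5-trimethyl-6-[(triisopropylsilyl)ethynyl]cyclohex-5-ene-3,4-diol, via acid chloride 15 (not isolated), via Barton ester 16 (not isolated)
Conditions: (COCl)2, DMF (cat.), CH2Cl2, 0 °C → rt; sodium 2-thioxopyridin-1-olate, DMAP (cat.), toluene, dark; t-BuSH, hν (W lamp), 15 °C
Reagents that add atoms: none
Why: Neutral conversion of the silyl ester into the acid chloride followed by Barton reductive decarboxylation removes the helper carbon, the secondary β-alkoxy C2 radical simply abstracts H from the thiol so that both C2 epimers become one CH2 compound, and the TIPS-capped tetrasubstituted enyne offers the thiyl radical no accessible or isomerisable π bond.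

**Step 8**
Reactants: 18 but-2-yn-1-ol
Product: 20 (E)-3-iodobut-2-en-1-ol, via bis-zirconated alkene 19 (not isolated)
Conditions: Cp2Zr(H)Cl (2.2 equiv), THF, rt, dark; I2, −78 → 0 °C; 1 M HCl
Reagents that add atoms: iodine, II
Why: syn-Hydrozirconation with the Schwartz reagent places zirconium on the less hindered, methyl-bearing alkyne carbon, and iodinolysis with retention gives the E-iodide.

**Step 9**
Reactants: 17 TIPS-enyne; 20 (E)-iodide
Product: 22 (2E)-5-[(3S,4R)-3,4-(isopropylidenedioxy)-1,1,5-trimethylcyclohex-5-en-6-yl]-3-methylpent-2-en-4-yn-1-ol (C15 alcohol), via terminal alkyne 21 (not isolated)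
Conditions: TBAF, THF, 0 °C → rt; then 20, Pd(PPh3)4 (cat.), CuI (cat.), i-Pr2NH, rt
Reagents that add atoms: none
Why: Fluoride desilylation and Sonogashira coupling in one pot form C8–C9 with retention of the iodide geometry, which fixes 9E, and both tolerate the free allylic alcohol and the acetonide.

**Step 10**
Reactants: 22 C15 alcohol
Product: 24 C15 triphenylphosphonium bromide (acetonide), via allylic bromide 23 (not isolated)
Conditions: CBr4, PPh3, CH2Cl2, 0 °C; then PPh3, EtOAc, rt
Reagents that add atoms: triphenylphosphine, c1ccc(cc1)P(c1ccccc1)c1ccccc1; carbon tetrabromide, BrC(Br)(Br)Br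
Why: Appel bromination (neutral SN2 at the primary allylic carbon) and quaternisation with PPh3 avoid the acid that could ionise the C4–O bond, and they keep the 9E geometry.

**Step 11**
Reactants: 24 acetonide salt
Product: 25 [(2E)-5-[(3S,4R)-3,4-dihydroxy-1,1,5-trimethylcyclohex-5-en-6-yl]-3-methylpent-2-en-4-ynyl]triphenylphosphonium bromide
Conditions: 48% aq. HBr (cat.), MeOH–H2O, rt
Reagents that add atoms: none
Why: Acid-catalysed acetal hydrolysis cleaves the ketal C–O bonds and not C3–O or C4–O, and the positive charge already in the molecule together with the neighbouring C3 oxygen disfavours allylic ionisation at C4, so the cis-diol is kept.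

**Step 12**
Reactants: 26 (4R,6R)-4-hydroxy-2,2,6-trimethylcyclohexanone (actinol)
Product: 27 (4R,6R)-2,2,6-trimethyl-4-(triethylsilyloxy)cyclohexanone
Conditions: TESCl, imidazole, CH2Cl2, 0 °C → rt
Reagents that add atoms: chlorotriethylsilane, CC[Si](Cl)(CC)CC
Why: Routine silylation masks the carbinol proton for the enolate step and leaves the stereocentre untouched.

**Step 13**
Reactants: 27 TES ether
Product: 29 (4R)-2,6,6-trimethyl-4-(triethylsilyloxy)cyclohex-1-en-1-yl triflate, via lithium enolate 28 (not isolated)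
Conditions: LDA, THF, −78 → 0 °C; PhNTf2, 0 °C → rt
Reagents that add atoms: N-phenylbis(trifluoromethanesulfonimide), O=S(=O)(N(c1ccccc1)S(=O)(=O)C(F)(F)F)C(F)(F)F
Why: Enol triflate formation is regiochemically unambiguous, because only the methyl-bearing α-carbon carries a proton, and it removes the dispensable C6 centre of actinol.

**Step 14**
Reactants: 29 enol triflate; 30 (E)-3-methylpent-2-en-4-yn-1-ol
Product: 31 (2E)-3-methyl-5-[(4R)-2,6,6-trimethyl-4-(triethylsilyloxy)cyclohex-1-enyl]pent-2-en-4-yn-1-ol
Conditions: Pd(PPh3)4 (cat.), CuI (cat.), Et3N, DMF, rt → 45 °C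
Reagents that add atoms: none
Why: Sonogashira coupling of the hindered cyclohexenyl triflate with a terminal enyne forms C6'–C7' and carries the E-alkene of 30 through unchanged.

**Step 15**
Reactants: 31 C15 alcohol
Product: 32 [(2E)-5-[(4R)-4-hydroxy-2,6,6-trimethylcyclohex-1-enyl]-3-methylpent-2-en-4-ynyl]triphenylphosphonium bromide
Conditions: PPh3·HBr (slight excess), MeOH, rt
Reagents that add atoms: triphenylphosphine hydrobromide, Br.c1ccc(cc1)P(c1ccccc1)c1ccccc1
Why: Phosphonium salt formation from a primary allylic alcohol with PPh3·HBr is standard carotenoid practice, and the same acidic methanol solvolyses the TES ether, while the non-allylic C3' carbinol is inert.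

**Step 16**
Reactants: 32 phosphonium salt; 33 (2E,4E,6E)-2,7-dimethylocta-2,4,6-trienedial (3 equiv)
Product: 35 C25 apo-aldehyde (all-E), via ylide 34 (not isolated)
Conditions: NaOMe, MeOH–CH2Cl2, 0 °C → rt, dark; heptane, 80 °C
Reagents that add atoms: none
Why: Wittig olefination with a semi-stabilised allylic ylide tolerates the free hydroxyl, the excess of the symmetrical dial limits reaction to one end, and the sterically hindered 11'Z isomer should relax thermally to E.

**Step 17**
Reactants: 25 diol phosphonium salt; 35 C25 aldehyde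
Product: 37 (3S,4R,3'R)-7,8,7',8'-tetradehydro-β,β-carotene-3,4,3'-triol (target), via ylide 36 (not isolated)
Conditions: NaOMe, MeOH–CH2Cl2, 0 °C → rt, dark, Ar; EtOH, 70 °C (brief); crystallisation
Reagents that add atoms: none
Why: A second Wittig olefination in methanolic methoxide forms C11=C12 in the presence of all three free hydroxyls, so no deprotection is needed on the polyene, and mild warming should convert the hindered 11Z isomer into all-E without touching the remote stereocentres.

**Compound list**
1 | D-digitoxose (2,6-dideoxy-D-ribo-hexose, pyranose form) | C[C@H]1OC(O)C[C@H](O)[C@@H]1O | starting material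
2 | 2,6-dideoxy-3,4-O-isopropylidene-D-ribo-hexopyranose | C[C@H]1OC(O)C[C@@H]2OC(C)(C)O[C@H]12 | intermediate
3 | 2,6-dideoxy-3,4-O-isopropylidene-D-ribo-hexono-1,5-lactone | C[C@H]1OC(=O)C[C@@H]2OC(C)(C)O[C@H]12 | intermediate (not isolated)
4 | methyl 2-[(4S,5R)-5-[(1R)-1-hydroxyethyl]-2,2-dimethyl-1,3-dioxolan-4-yl]acetate | C[C@@H](O)[C@H]1OC(C)(C)O[C@H]1CC(=O)OC | intermediate
5 | methyl 2-[(4S,5S)-5-acetyl-2,2-dimethyl-1,3-dioxolan-4-yl]acetate | CC(=O)[C@H]1OC(C)(C)O[C@H]1CC(=O)OC | intermediate
6 | 1,1-dibromo-2-methylprop-1-ene | CC(C)=C(Br)Br | starting material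
7 | (triisopropylsilyl)acetylene | C#C[Si](C(C)C)(C(C)C)C(C)C | starting material
8 | (3-bromo-4-methylpent-3-en-1-yn-1-yl)triisopropylsilane | CC(C)=C(Br)C#C[Si](C(C)C)(C(C)C)C(C)C | intermediate
9 | alkenyllithium from 8 | CC(C)=C([Li])C#C[Si](C(C)C)(C(C)C)C(C)C | intermediate (not isolated)
10 | alkenylcerium dichloride | CC(C)=C([Ce](Cl)Cl)C#C[Si](C(C)C)(C(C)C)C(C)C | intermediate (not isolated)
11 | open-chain tertiary alkoxide (drawn as the alcohol, C5 epimers) | CC(O)(C(C#C[Si](C(C)C)(C(C)C)C(C)C)=C(C)C)[C@H]1OC(C)(C)O[C@H]1CC(=O)OC | intermediate (not isolated)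
12 | 5-C-alkenyl 2,6-dideoxy-3,4-O-isopropylidene-hexono-1,5-lactone (C5 epimers, cis-acetonide as in 5) | CC1(OC(=O)C[C@@H]2OC(C)(C)O[C@H]12)C(C#C[Si](C(C)C)(C(C)C)C(C)C)=C(C)C | intermediate
13 | cyclic TBS ketene acetal of 12 | CC1(OC(O[Si](C)(C)C(C)(C)C)=C[C@@H]2OC(C)(C)O[C@H]12)C(C#C[Si](C(C)C)(C(C)C)C(C)C)=C(C)C | intermediate (not isolated)
14 | TBS (3S,4R)-3,4-(isopropylidenedioxy)-1,1,5-trimethyl-6-[(triisopropylsilyl)ethynyl]cyclohex-5-ene-2-carboxylate (C2 epimers) | CC1=C(C#C[Si](C(C)C)(C(C)C)C(C)C)C(C)(C)C(C(=O)O[Si](C)(C)C(C)(C)C)[C@@H]2OC(C)(C)O[C@H]12 | intermediate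
15 | acid chloride | CC1=C(C#C[Si](C(C)C)(C(C)C)C(C)C)C(C)(C)C(C(=O)Cl)[C@@H]2OC(C)(C)O[C@H]12 | intermediate (not isolated)
16 | Barton ester (2-thioxopyridin-1-yl ester) | CC1=C(C#C[Si](C(C)C)(C(C)C)C(C)C)C(C)(C)C(C(=O)ON3C=CC=CC3=S)[C@@H]2OC(C)(C)O[C@H]12 | intermediate (not isolated)
17 | acetonide of (3S,4R)-1,1,5-trimethyl-6-[(triisopropylsilyl)ethynyl]cyclohex-5-ene-3,4-diol | CC1=C(C#C[Si](C(C)C)(C(C)C)C(C)C)C(C)(C)C[C@@H]2OC(C)(C)O[C@H]12 | intermediate
18 | but-2-yn-1-ol | CC#CCO | starting material
19 | (E)-C,O-bis(chlorozirconocenyl)but-2-en-1-olate (Cp drawn σ-bonded) | C/C([Zr](Cl)(C1C=CC=C1)C1C=CC=C1)=C\CO[Zr](Cl)(C1C=CC=C1)C1C=CC=C1 | intermediate (not isolated)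
20 | (E)-3-iodobut-2-en-1-ol | C/C(I)=C\CO | intermediate
21 | terminal alkyne (acetonide) | CC1=C(C#C)C(C)(C)C[C@@H]2OC(C)(C)O[C@H]12 | intermediate (not isolated)
22 | left C15 alcohol (acetonide, 9E) | CC1=C(C#C/C(C)=C/CO)C(C)(C)C[C@@H]2OC(C)(C)O[C@H]12 | intermediate
23 | left C15 allylic bromide | CC1=C(C#C/C(C)=C/CBr)C(C)(C)C[C@@H]2OC(C)(C)O[C@H]12 | intermediate (not isolated)
24 | left C15 phosphonium bromide (acetonide) | CC1=C(C#C/C(C)=C/C[P+](c3ccccc3)(c3ccccc3)c3ccccc3)C(C)(C)C[C@@H]2OC(C)(C)O[C@H]12.[Br-] | intermediate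
25 | left C15 phosphonium bromide (3S,4R-diol) | CC1=C(C#C/C(C)=C/C[P+](c2ccccc2)(c2ccccc2)c2ccccc2)C(C)(C)C[C@H](O)[C@@H]1O.[Br-] | intermediate
26 | (4R,6R)-4-hydroxy-2,2,6-trimethylcyclohexanone (actinol) | CC1(C)C[C@H](O)C[C@@H](C)C1=O | starting material
27 | actinol TES ether | CC1(C)C[C@H](O[Si](CC)(CC)CC)C[C@@H](C)C1=O | intermediate
28 | lithium enolate of 27 | CC1=C(O[Li])C(C)(C)C[C@H](O[Si](CC)(CC)CC)C1 | intermediate (not isolated)
29 | (4R)-2,6,6-trimethyl-4-(triethylsilyloxy)cyclohex-1-enyl triflate | CC1=C(OS(=O)(=O)C(F)(F)F)C(C)(C)C[C@H](O[Si](CC)(CC)CC)C1 | intermediate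
30 | (E)-3-methylpent-2-en-4-yn-1-ol | C#C/C(C)=C/CO | starting material
31 | right C15 alcohol (TES ether) | CC1=C(C#C/C(C)=C/CO)C(C)(C)C[C@H](O[Si](CC)(CC)CC)C1 | intermediate
32 | right C15 hydroxy phosphonium bromide | CC1=C(C#C/C(C)=C/C[P+](c2ccccc2)(c2ccccc2)c2ccccc2)C(C)(C)C[C@H](O)C1.[Br-] | intermediate
33 | (2E,4E,6E)-2,7-dimethylocta-2,4,6-trienedial | O=C/C(C)=C/C=C/C=C(C)/C=O | starting material
34 | ylide from 32 | CC1=C(C#C/C(C)=C/C=P(c2ccccc2)(c2ccccc2)c2ccccc2)C(C)(C)C[C@H](O)C1 | intermediate (not isolated)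
35 | C25 aldehyde, (3R)-3-hydroxy-7,8-didehydro-12'-apo-β-caroten-12'-al | CC1=C(C#C/C(C)=C/C=C/C(C)=C/C=C/C=C(C)/C=O)C(C)(C)C[C@H](O)C1 | intermediate
36 | ylide from 25 | CC1=C(C#C/C(C)=C/C=P(c2ccccc2)(c2ccccc2)c2ccccc2)C(C)(C)C[C@H](O)[C@@H]1O | intermediate (not isolated)
37 | (3S,4R,3'R)-7,8,7',8'-tetradehydro-β,β-carotene-3,4,3'-triol | CC1=C(C#C/C(C)=C/C=C/C(C)=C/C=C/C=C(C)/C=C/C=C(\C)C#CC2=C(C)[C@@H](O)[C@@H](O)CC2(C)C)C(C)(C)C[C@H](O)C1 | target

**Step count**
Total step count: 17. Longest linear sequence: 10 steps (1, 2, 3, 5, 6, 7, 9, 10, 11, 17).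

**Steps most likely to fail**

Step 6. What may go wrong:
- β-elimination of O3 from the lactone enolate could outrun silylation.
- On heating, the tertiary allylic C5–O bond could ionise and lose a proton before the crowded quaternary centre forms.

The fallback gives up the ring closure and uses the ready-made ring of actinol, whose C3 already has the required spatial sense. It sets out from enol triflate 29 and alkyne 7.
- Sonogashira coupling gives the TIPS-enyne TES ether F1.
- Allylic oxidation of the C4 methylene (CrO3·3,5-dimethylpyrazole, CH2Cl2, −20 °C) gives the 4-enone F2.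
- L-Selectride, held to the 1,2-mode by the fully substituted β-carbon and attacking from the equatorial side, should give the cis 4-alcohol F3.
- CSA, 2,2-dimethoxypropane and MeOH–acetone exchange the TES group for the acetonide. The cis-diol forms it preferentially.
- The route is rejoined at 17.

Step 5. What may go wrong:
- The organometal could attack the ester.
- The ketone could be enolised, with loss of O3 or epimerisation at C4.
- Ring closure could stay incomplete, and the liberated methoxide could degrade the lactone.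

The fallback separates addition from ring closure. It sets out from 5.
- Me3SnOH (DCE, 60 °C) gives the keto acid F4.
- Its lithium carboxylate (LiHMDS, 1 equiv, −78 °C) is inert to 10, so only the ketone reacts and the tertiary hydroxy acid F5 results.
- F5 is closed by acyl activation (2,4,6-trichlorobenzoyl chloride, Et3N, DMAP, toluene) under methoxide-free conditions.
- The route is rejoined at 12.

Step 17. What may go wrong:
- E/Z control at C11=C12 could be poor.
- The thermal correction could cause drift towards 9Z isomers.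
- The polyene could erode under basic conditions.

The fallback moves the last bond to C8–C9, an sp–sp2 bond made with retention. It sets out from 20, 35 and 17.
- Iodide 20 is turned (CBr4, PPh3) into (E)-1-bromo-3-iodobut-2-ene F6.
- Arbuzov reaction with P(OEt)3 gives diethyl (E)-3-iodobut-2-enylphosphonate F7.
- E-selective Horner–Wadsworth–Emmons reaction of F7 (NaHMDS, excess anion) with 35 gives the C29 polyenyl iodide F8.
- Separately, 17 is desilylated (TBAF) to 21, which is isolated this time and hydrolysed (aq. AcOH) to the diol alkyne F9.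
- Sonogashira coupling of F8 with F9 (Pd(PPh3)4, CuI, i-Pr2NH, THF, rt) rejoins the route at 37.

**Further compounds**
F1 | step 6 | triethyl{[(1R)-3,5,5-trimethyl-4-[(triisopropylsilyl)ethynyl]cyclohex-3-en-1-yl]oxy}silane | CC1=C(C#C[Si](C(C)C)(C(C)C)C(C)C)C(C)(C)C[C@H](O[Si](CC)(CC)CC)C1
F2 | step 6 | 4-enone of F1 (carotenoid C4=O, 3S) | CC1=C(C#C[Si](C(C)C)(C(C)C)C(C)C)C(C)(C)C[C@H](O[Si](CC)(CC)CC)C1=O
F3 | step 6 | cis (3S,4R)-4-hydroxy-3-triethylsilyloxy enyne | CC1=C(C#C[Si](C(C)C)(C(C)C)C(C)C)C(C)(C)C[C@H](O[Si](CC)(CC)CC)[C@@H]1O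
F4 | step 5 | 2-[(4S,5S)-5-acetyl-2,2-dimethyl-1,3-dioxolan-4-yl]acetic acid | CC(=O)[C@H]1OC(C)(C)O[C@H]1CC(=O)O
F5 | step 5 | tertiary hydroxy acid (C5 epimers) | CC(O)(C(C#C[Si](C(C)C)(C(C)C)C(C)C)=C(C)C)[C@H]1OC(C)(C)O[C@H]1CC(=O)O
F6 | step 17 | (E)-1-bromo-3-iodobut-2-ene | C/C(I)=C\CBr
F7 | step 17 | diethyl (E)-3-iodobut-2-enylphosphonate | C/C(I)=C\CP(=O)(OCC)OCC
F8 | step 17 | C29 all-E polyenyl iodide (3R-hydroxy ring) | CC1=C(C#C/C(C)=C/C=C/C(C)=C/C=C/C=C(C)/C=C/C=C(\C)I)C(C)(C)C[C@H](O)C1
F9 | step 17 | (3S,4R)-6-ethynyl-1,1,5-trimethylcyclohex-5-ene-3,4-diol | C#CC1=C(C)[C@@H](O)[C@@H](O)CC1(C)C
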